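The numbers in the tables are simulated with made-up constants.

No rate constant is given for the elm flask, so I work without one, from its charges at one end and its first reading at the other.

common to all: electrophile 0.050 M
- elm: nucleophile 0.065 M; temperature 35 °C; the very flask that is asked about, followed so far
- alder: nucleophile 0.065 M; temperature 30 °C; run made earlier
- flask: nucleophile 0.0650 M; temperature 35 °C; time 5.0 min

- elm (time / min: target / %): 0.833: 32; 1.50: 38; 2.50: 45; 3.00: 41; 4.00: 47
- alder (time / min: target / %): 0.833: 22; 1.50: 35; 2.50: 40; 3.00: 44; 4.00: 47

(each reading ± 2 percentage points)

- red: at 5.0 min take out 90 % of the acid set free then present, then wait 1.5 min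
- blue: change nothing and wait 1.5 min more
- teal: at 5.0 min raise the temperature by 15 K, then wait 1.5 min
- amber: at 5.0 min add nucleophile, 100 % of the amount charged, then wait 1.5 min

1. target, in percent of the electrophile first charged, at 5.0 min
2. which option adds most target ("none" when 2 percentage points or less is all one gets) (red / blue / teal / amber / none)
3. target present, in percent of the electrophile first charged, after red
4. target present, in percent of the electrophile first charged, after teal

- what is added takes up no volume worth counting
- what was read earlier has a scatter of 2 percentage points, one standard deviation

Each target sets free an acid, and I suppose that this acid takes a further nucleophile out of play, so that each target costs two nucleophile.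

ceiling = c_nucleophile / (2 c_electrophile) = 65.0 %

This acid ceiling, the charge of nucleophile over twice the charge of electrophile, is the share of charged electrophile that can turn into target on that count, and on the same count the nucleophile is the limiting reagent. To join the two ends, I use the second-order law with that cost: for a converted share f, G grows in proportion to time.

G = ln[ceiling (1 − f) / (ceiling − f)]

first reading, 32 % at 0.833 min: G = 0.292

f at 4.00 min = 58.3 %

f at 5.0 min = 60.6 %

My first upper bound is therefore 60.6 %. But the line stands higher than the last reading, so I keep just its last rise and add it to that reading.

upper bound = 47 % + 2.3 percentage points = 49.2 %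

lower bound, mean of the last three elm readings = 44.3 %

These two marks are my estimates read off scattered readings, not limits of the elm flask.

Amber raises the ceiling to 130 %, past the whole charge of electrophile, while red and teal leave the nucleophile charge as it is, so I commit to amber.

The forecast gives 47.5 % (from 45.5 % to 49.5 %), inside my bracket , with 60 % after red, 44 % after teal, amber as its choice, and the judgement that “waiting adds nothing”.

The elm flask gives 47.8 %, inside the bracket . Amber adds most, 14 points, against 6.8 points for teal, 2.2 points for red and 1.5 points for blue; red ends at 50.1 % and teal at 54.6 %.

    electrophile + nucleophile → acid set free + target (k = 0.180 L mol⁻¹ s⁻¹, Ea = 49.0 kJ mol⁻¹)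
    nucleophile + acid set free ⇌ protonated nucleophile, settled at all times (K = 830 L mol⁻¹, ΔH = −41.0 kJ mol⁻¹)
    target ⇌ isomer of the product (K = 0.330, k = 0.00330 s⁻¹, Ea = 94.0 kJ mol⁻¹, ΔH = −13.0 kJ mol⁻¹)
    2 electrophile → homo dimer (k = 0.0140 L mol⁻¹ s⁻¹, Ea = 72.0 kJ mol⁻¹)
    (constants at 35 °C)

The neighbour flask with 0.016 M of nucleophile has a ceiling of 16.0 %, and at 5.00 min its target and isomer of the product together reach 18.9 %, more than that. The elm flask at 5.00 min holds 61.8 % of the two, less than its ceiling, and it is not at rest: target is still made 2.08 times faster than it is used up. Left alone in the elm flask until 50.0 min, the acid set free climbs from 0.00428 M to 0.0160 M, target and isomer of the product together stand at 79.2 %, above the ceiling, and target reaches 59.6 %.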